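**Plan**

Labels: the flavone has rings A (benzo), C (pyranone) and B (2-aryl). The flavan has rings D (benzo), F (pyran) and E (2-aryl), with atoms O1, C2, C3, C4, C4a, C5 to C8 and C8a.
Cuts, in order: the six O-protecting groups; the C3–C4 saturation (back to a flav-3-ene); flavan C4–C4a (alkyne hydroarylation); O1–C2 (propargylic etherification); flavone C3–flavan C6 (Negishi coupling).
Forward: rings A, C and B come ready-made in apigenin, which is benzylated and iodinated at C3. Ring D is built as a 2,6-dibenzyloxy-4-oxygenated phenyl iodide and joined through zinc. The freed para phenol (future O1) then takes up the C2–C3–C4 chain with ring E, and ring F closes last.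
Enabling feature: before ring F exists, flavan C4a and C8 are the two equivalent CH carbons ortho to O1 on ring D. The para carbon C6 already holds flavone C3 between the C5 and C7 benzyloxy groups, so a chain anchored on O1 can only close to the 6-linked flavan and never to the 8-linked isomer.
Stereochemistry: the single stereocentre, flavan C2 (S), is set by a copper–pybox catalyst in an enantioconvergent etherification. After that it is only carried along, shielded from ionisation by the electron-poor pivaloyloxyphenyl ring E.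

Key step: step 13

Assumption: (R,R)-Ph-pybox is written as the ligand that gives the S ether. The sense of induction is to be fixed by a model run with 3,5-dimethoxyphenol, and the commercial (S,S) ligand is used if it turns out opposite.
Assumption: once ring F is closed, the flavone C3–flavan C6 axis has four unlike flanking groups. The ring-closed intermediates may therefore show slowly interconverting rotamers, which are taken not to be separable stereoisomers because the target is defined at C2 only.

Step 1
Reactants: 1 3,5-bis(benzyloxy)phenol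
Product: 3 2,6-bis(benzyloxy)-4-hydroxybenzaldehyde, via aryl iminium chloride 2 (not isolated)
Conditions: POCl3, DMF, 0 °C to rt; then H2O, 0 °C
Reagents that add atoms: N,N-dimethylformamide CN(C)C=O; water O
Why: Vilsmeier–Haack formylation of 3,5-dialkoxyphenols is known to go mainly para to the free hydroxyl, that is at the carbon between the two ethers, and the chelated, much less polar ortho-hydroxy isomer should be removable by chromatography or crystallisation.

Step 2
Reactants: 3 2,6-bis(benzyloxy)-4-hydroxybenzaldehyde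
Product: 4 2,6-bis(benzyloxy)-4-(methoxymethoxy)benzaldehyde
Conditions: MOMCl, i-Pr2NEt, CH2Cl2, 0 °C to rt
Reagents that add atoms: chloromethyl methyl ether COCCl
Why: Williamson-type O-alkylation of the acidic para-formyl phenol installs an acetal ether that should withstand oxidant, base, iodine and organolithium chemistry and can later be removed by mild acid without touching benzyl ethers.

Step 3
Reactants: 4 2,6-bis(benzyloxy)-4-(methoxymethoxy)benzaldehyde
Product: 5 2,6-bis(benzyloxy)-4-(methoxymethoxy)benzoic acid
Conditions: NaClO2, NaH2PO4, 2-methyl-2-butene (large excess), t-BuOH–THF–H2O, rt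
Reagents that add atoms: sodium chlorite [Na+].[O-]Cl=O
Why: Pinnick oxidation converts electron-rich, hindered benzaldehydes to the acids under buffered conditions that spare acetal and benzyl ethers, the excess alkene intercepting HOCl before it can chlorinate the activated ring.

Step 4
Reactants: 5 2,6-bis(benzyloxy)-4-(methoxymethoxy)benzoic acid
Product: 6 1,3-bis(benzyloxy)-2-iodo-5-(methoxymethoxy)benzene
Conditions: I2, K3PO4, MeCN, 100 °C (sealed tube)
Reagents that add atoms: iodine II
Why: Base-promoted, transition-metal-free decarboxylative iodination (a Hunsdiecker-type ipso substitution) is established for 2,6-dialkoxybenzoic acids and places iodine exactly on the carbon between the two benzyloxy groups, a site that direct halogenation of the parent phenol, which goes ortho to the hydroxyl, would not reach.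

Step 5
Reactants: 7 apigenin (5,7-dihydroxy-2-(4-hydroxyphenyl)-4H-chromen-4-one)
Product: 8 5,7-bis(benzyloxy)-2-[4-(benzyloxy)phenyl]-4H-chromen-4-one (tri-O-benzylapigenin)
Conditions: BnBr (excess), K2CO3, DMF, 80 °C
Reagents that add atoms: benzyl bromide BrCc1ccccc1
Why: Threefold Williamson benzylation, in which heating with excess bromide in DMF is what brings the hydrogen-bonded 5-hydroxyl to react as well, as is known for perbenzylation of 5-hydroxyflavones.

Step 6
Reactants: 8 tri-O-benzylapigenin
Product: 10 5,7-bis(benzyloxy)-2-[4-(benzyloxy)phenyl]-3-iodo-4H-chromen-4-one, via 3-lithioflavone 9 (not isolated)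
Conditions: LiN(i-Pr)2, THF, −78 °C; then I2, −78 °C to rt
Reagents that add atoms: iodine II
Why: Deprotonation of flavones by lithium amide bases occurs at C3, the vinylic CH next to the carbonyl, and iodine quench of this vinyllithium avoids electrophilic iodination conditions, which would attack C6 or C8 of the electron-rich ring A instead.

Step 7
Reactants: 6 1,3-bis(benzyloxy)-2-iodo-5-(methoxymethoxy)benzene; 10 3-iodo-tri-O-benzylapigenin
Product: 13 5,7-bis(benzyloxy)-2-[4-(benzyloxy)phenyl]-3-[2,6-bis(benzyloxy)-4-(methoxymethoxy)phenyl]-4H-chromen-4-one, via aryllithium 11 (not isolated), via arylzinc chloride 12 (not isolated)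
Conditions: 6, n-BuLi, THF, −78 °C; ZnCl2, −78 °C to rt; then 10, Pd2(dba)3 (cat), RuPhos, THF, 65 °C
Reagents that add atoms: none
Why: Negishi cross-coupling, in which fast iodine–lithium exchange and transmetalation give a 2,6-dialkoxyarylzinc free of the protodeboronation problem of the matching boronic acid, the alpha-iodoenone adds readily to zerovalent palladium, and the bulky biaryl phosphine belongs to the ligand class known to deliver biaryls with four ortho substituents.

Step 8
Reactants: 13 MOM-protected 3-arylflavone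
Product: 14 5,7-bis(benzyloxy)-2-[4-(benzyloxy)phenyl]-3-[2,6-bis(benzyloxy)-4-hydroxyphenyl]-4H-chromen-4-one (flavone phenol)
Conditions: HCl (cat), MeOH–THF, 45 °C
Reagents that add atoms: none
Why: Acid-catalysed acetal exchange (MOM cleavage) in methanol frees only the para phenol, since benzyl aryl ethers and the chromone are inert to dilute HCl at this temperature.

Step 9
Reactants: 15 4-hydroxybenzaldehyde
Product: 16 4-formylphenyl pivalate
Conditions: PivCl, Et3N, DMAP (cat), CH2Cl2, 0 °C to rt
Reagents that add atoms: pivaloyl chloride CC(C)(C)C(=O)Cl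
Why: Simple O-acylation with an acid chloride gives an ester that is hindered enough for the coming Grignard and amine-base steps and that makes ring E electron-poor, which is what later holds the benzylic C2–O1 bond together.

Step 10
Reactants: 16 4-formylphenyl pivalate
Product: 17 rac-4-(1-hydroxyprop-2-yn-1-yl)phenyl pivalate
Conditions: HC≡CMgBr, THF, −78 to −20 °C; then aq NH4Cl
Reagents that add atoms: ethynylmagnesium bromide C#C[Mg]Br
Why: 1,2-Addition of an alkynyl Grignard reagent to the aldehyde is far faster at low temperature than attack on the hindered pivalate, and the carbinol may be racemic because the later etherification is enantioconvergent.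

Step 11
Reactants: 17 rac-4-(1-hydroxyprop-2-yn-1-yl)phenyl pivalate
Product: 18 rac-4-{1-[(tert-butoxycarbonyl)oxy]prop-2-yn-1-yl}phenyl pivalate
Conditions: Boc2O, DMAP (cat), CH2Cl2, 0 °C to rt
Reagents that add atoms: di-tert-butyl dicarbonate CC(C)(C)OC(=O)OC(=O)OC(C)(C)C
Why: DMAP-catalysed carbonate formation installs a leaving group that later falls apart to CO2 and tert-butoxide, an internal base too hindered to compete with the phenol as nucleophile or to cleave the pivalate.

Step 12
Reactants: 14 flavone phenol; 18 racemic propargylic tert-butyl carbonate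
Product: 19 4-[(1S)-1-{3,5-bis(benzyloxy)-4-[5,7-bis(benzyloxy)-2-(4-benzyloxyphenyl)-4-oxo-4H-chromen-3-yl]phenoxy}prop-2-yn-1-yl]phenyl pivalate ((S)-aryl propargyl ether)
Conditions: Cu(MeCN)4BF4 (5 mol %), (R,R)-Ph-pybox (2,6-bis[(4R)-4-phenyl-4,5-dihydrooxazol-2-yl]pyridine, 6 mol %), i-Pr2NEt, THF, −20 °C
Reagents that add atoms: none
Why: Copper-catalysed asymmetric propargylic etherification of phenols, in which both enantiomers of 18 pass through the copper acetylide into one planar copper allenylidene and the pybox ligand on monovalent copper leaves one face open, so that the phenoxide oxygen of 14 adds to the gamma carbon and sets C2 as S.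

Step 13
Reactants: 19 (S)-aryl propargyl ether
Product: 20 (2S)-5,7-bis(benzyloxy)-6-{5,7-bis(benzyloxy)-2-[4-(benzyloxy)phenyl]-4-oxo-4H-chromen-3-yl}-2-[4-(pivaloyloxy)phenyl]-2H-chromene (penta-O-benzyl 4'-O-pivaloyl flav-3-ene)
Conditions: Ph3PAuNTf2 (3 mol %), dry CH2Cl2, 0 °C to rt, exclusion of light
Reagents that add atoms: none
Why: The cationic monovalent gold centre binds the terminal alkyne of 19, a ring D CH carbon that lies ortho to O1 and para to a benzyloxy group attacks the terminal alkyne carbon, and rearomatisation followed by protodeauration of the vinylgold species releases 20, flavan C4–C4a being the one new skeletal bond. The closest known reaction type is the gold- or platinum-catalysed intramolecular hydroarylation of aryl propargyl ethers to 2H-chromenes, which runs at or below room temperature on electron-rich aryl rings. Pyran ring F closes in the 6-endo-dig mode, because the 5-exo-dig alternative would require attack at the internal alkyne carbon across a strained three-atom tether and is not the usual outcome for terminal alkynes. No stereocentre is created, and the S configuration at the spectator carbon C2 should persist because the pivaloyloxy group makes ring E a poor cation stabiliser and so disfavours heterolysis of the propargylic C2–O1 bond. Site selectivity needs no control, since C4a and C8 are interchanged by the local twofold symmetry of the 4-alkoxy-2,6-dibenzyloxyphenyl ring and closure at either one gives the same 6-linked constitution. Low temperature, darkness and immediate use of 20 guard against electrocyclic opening of the 2H-chromene, the remaining pathway that could erode the configuration.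

Step 14
Reactants: 20 penta-O-benzyl 4'-O-pivaloyl (2S)-flav-3-ene
Product: 21 (2S)-5,7-bis(benzyloxy)-6-{5,7-bis(benzyloxy)-2-[4-(benzyloxy)phenyl]-4-oxo-4H-chromen-3-yl}-2-[4-(pivaloyloxy)phenyl]chromane (penta-O-benzyl 4'-O-pivaloyl flavan)
Conditions: 2-nitrobenzenesulfonyl hydrazide (excess, in portions), Et3N, CH2Cl2, rt, exclusion of light
Reagents that add atoms: none
Why: Diimide reduction, with the diimide generated at room temperature, transfers two hydrogens in a concerted way to the unpolarised cis-disubstituted C3=C4 bond and leaves the allylic and benzylic C2–O1 bond, the benzyl ethers and the tetrasubstituted, polarised flavone double bond untouched, so C2 stays S.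

Step 15
Reactants: 21 penta-O-benzyl 4'-O-pivaloyl (2S)-flavan
Product: 22 (2S)-5,7-bis(benzyloxy)-6-{5,7-bis(benzyloxy)-2-[4-(benzyloxy)phenyl]-4-oxo-4H-chromen-3-yl}-2-(4-hydroxyphenyl)chromane (penta-O-benzyl flavan with free 4'-hydroxyl)
Conditions: NaOMe, MeOH–THF, 0 °C; then AcOH, 0 °C
Reagents that add atoms: none
Why: Methoxide transesterification cleaves the aryl pivalate quickly, and working at 0 °C with an acetic acid quench gives the 4-oxidobenzyl aryl ether no time to open through a para-quinone methide, the process that could racemise C2.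

Step 16
Reactants: 22 penta-O-benzyl (2S)-flavan with free 4'-hydroxyl
Product: 23 CNP0304187.1, (2S)-6-[5,7-dihydroxy-2-(4-hydroxyphenyl)-4-oxo-4H-chromen-3-yl]-2-(4-hydroxyphenyl)chromane-5,7-diol
Conditions: H2 (1 atm), 10% Pd/C, THF–MeOH, rt; filtration under argon
Reagents that add atoms: none
Why: Catalytic hydrogenolysis of benzyl aryl ethers at atmospheric pressure is the standard last step of flavan and catechin syntheses, in which the cyclic benzylic C2–O1 ether and the chromone double bond survive when the reaction is stopped at complete debenzylation.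

**Compound list**

1 | 3,5-bis(benzyloxy)phenol | Oc1cc(OCc2ccccc2)cc(OCc2ccccc2)c1 | starting material
2 | N-[2,6-bis(benzyloxy)-4-hydroxybenzylidene]-N-methylmethanaminium chloride | C[N+](C)=Cc1c(OCc2ccccc2)cc(O)cc1OCc1ccccc1.[Cl-] | intermediate
3 | 2,6-bis(benzyloxy)-4-hydroxybenzaldehyde | O=Cc1c(OCc2ccccc2)cc(O)cc1OCc1ccccc1 | intermediate
4 | 2,6-bis(benzyloxy)-4-(methoxymethoxy)benzaldehyde | O=Cc1c(OCc2ccccc2)cc(OCOC)cc1OCc1ccccc1 | intermediate
5 | 2,6-bis(benzyloxy)-4-(methoxymethoxy)benzoic acid | O=C(O)c1c(OCc2ccccc2)cc(OCOC)cc1OCc1ccccc1 | intermediate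
6 | 1,3-bis(benzyloxy)-2-iodo-5-(methoxymethoxy)benzene | Ic1c(OCc2ccccc2)cc(OCOC)cc1OCc1ccccc1 | intermediate
7 | apigenin | O=c1cc(-c2ccc(O)cc2)oc2cc(O)cc(O)c12 | starting material
8 | 5,7-bis(benzyloxy)-2-[4-(benzyloxy)phenyl]-4H-chromen-4-one | O=c1cc(-c2ccc(OCc3ccccc3)cc2)oc2cc(OCc3ccccc3)cc(OCc3ccccc3)c12 | intermediate
9 | 3-lithio derivative of 8 | [Li]c1c(-c2ccc(OCc3ccccc3)cc2)oc2cc(OCc3ccccc3)cc(OCc3ccccc3)c2c1=O | intermediate
10 | 5,7-bis(benzyloxy)-2-[4-(benzyloxy)phenyl]-3-iodo-4H-chromen-4-one | O=c1c(I)c(-c2ccc(OCc3ccccc3)cc2)oc2cc(OCc3ccccc3)cc(OCc3ccccc3)c12 | intermediate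
11 | [2,6-bis(benzyloxy)-4-(methoxymethoxy)phenyl]lithium | [Li]c1c(OCc2ccccc2)cc(OCOC)cc1OCc1ccccc1 | intermediate
12 | [2,6-bis(benzyloxy)-4-(methoxymethoxy)phenyl]zinc chloride | Cl[Zn]c1c(OCc2ccccc2)cc(OCOC)cc1OCc1ccccc1 | intermediate
13 | 5,7-bis(benzyloxy)-2-[4-(benzyloxy)phenyl]-3-[2,6-bis(benzyloxy)-4-(methoxymethoxy)phenyl]-4H-chromen-4-one | O=c1c(-c2c(OCc3ccccc3)cc(OCOC)cc2OCc2ccccc2)c(-c2ccc(OCc3ccccc3)cc2)oc2cc(OCc3ccccc3)cc(OCc3ccccc3)c12 | intermediate
14 | 5,7-bis(benzyloxy)-2-[4-(benzyloxy)phenyl]-3-[2,6-bis(benzyloxy)-4-hydroxyphenyl]-4H-chromen-4-one | O=c1c(-c2c(OCc3ccccc3)cc(O)cc2OCc2ccccc2)c(-c2ccc(OCc3ccccc3)cc2)oc2cc(OCc3ccccc3)cc(OCc3ccccc3)c12 | intermediate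
15 | 4-hydroxybenzaldehyde | O=Cc1ccc(O)cc1 | starting material
16 | 4-formylphenyl pivalate | O=Cc1ccc(OC(=O)C(C)(C)C)cc1 | intermediate
17 | rac-4-(1-hydroxyprop-2-yn-1-yl)phenyl pivalate | C#CC(O)c1ccc(OC(=O)C(C)(C)C)cc1 | intermediate
18 | rac-4-{1-[(tert-butoxycarbonyl)oxy]prop-2-yn-1-yl}phenyl pivalate | C#CC(OC(=O)OC(C)(C)C)c1ccc(OC(=O)C(C)(C)C)cc1 | intermediate
19 | (S)-aryl propargyl ether of 14 with a 4-pivaloyloxyphenyl group on the carbinol carbon | C#C[C@@H](c1ccc(OC(=O)C(C)(C)C)cc1)Oc1cc(OCc2ccccc2)c(-c2c(-c3ccc(OCc4ccccc4)cc3)oc3cc(OCc4ccccc4)cc(OCc4ccccc4)c3c2=O)c(OCc2ccccc2)c1 | intermediate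
20 | penta-O-benzyl 4'-O-pivaloyl (2S)-flav-3-ene | O=c1c(-c2c(OCc3ccccc3)cc3c(c2OCc2ccccc2)C=C[C@@H](c2ccc(OC(=O)C(C)(C)C)cc2)O3)c(-c2ccc(OCc3ccccc3)cc2)oc2cc(OCc3ccccc3)cc(OCc3ccccc3)c12 | intermediate
21 | penta-O-benzyl 4'-O-pivaloyl (2S)-flavan | O=c1c(-c2c(OCc3ccccc3)cc3c(c2OCc2ccccc2)CC[C@@H](c2ccc(OC(=O)C(C)(C)C)cc2)O3)c(-c2ccc(OCc3ccccc3)cc2)oc2cc(OCc3ccccc3)cc(OCc3ccccc3)c12 | intermediate
22 | penta-O-benzyl (2S)-flavan with free 4'-hydroxyl | O=c1c(-c2c(OCc3ccccc3)cc3c(c2OCc2ccccc2)CC[C@@H](c2ccc(O)cc2)O3)c(-c2ccc(OCc3ccccc3)cc2)oc2cc(OCc3ccccc3)cc(OCc3ccccc3)c12 | intermediate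
23 | CNP0304187.1 | O=c1c(-c2c(O)cc3c(c2O)CC[C@@H](c2ccc(O)cc2)O3)c(-c2ccc(O)cc2)oc2cc(O)cc(O)c12 | target

**Summary**

Total step count: 16.
Longest linear sequence: 11 steps (steps 1, 2, 3, 4, 7, 8, 12, 13, 14, 15, 16).

**Steps most likely to fail**

Step 7.
- What may go wrong: transmetalation and reductive elimination at a bond flanked on all four sides may be slower than protonation or homocoupling of the zinc reagent and reduction of the iodoflavone.
- Fallback (sets out from 6, returns at 14): the aryl–C3 bond is made on an open chain and ring C is closed afterwards.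
  - Commercial 1-[2,4-bis(benzyloxy)-6-hydroxyphenyl]ethanone is converted with NaH and MOMCl in DMF into 1-[2,4-bis(benzyloxy)-6-(methoxymethoxy)phenyl]ethanone F1.
  - Palladium-catalysed ketone alpha-arylation of F1 with 6 (Pd2(dba)3, XPhos, NaOt-Bu, toluene, 80 °C) joins the hindered aryl group to an unhindered primary enolate carbon. It should give the deoxybenzoin 1-[2,4-bis(benzyloxy)-6-(methoxymethoxy)phenyl]-2-[2,6-bis(benzyloxy)-4-(methoxymethoxy)phenyl]ethanone F2.
  - The lithium enolate of F2 (LiN(SiMe3)2, THF, −78 °C) is C-acylated with commercial 4-benzyloxybenzoyl chloride to the 2-aryl-1,3-diketone 1-[2,4-bis(benzyloxy)-6-(methoxymethoxy)phenyl]-2-[2,6-bis(benzyloxy)-4-(methoxymethoxy)phenyl]-3-[4-(benzyloxy)phenyl]propane-1,3-dione F3.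
  - HCl in MeOH–THF at 50 °C then removes both MOM groups and cyclodehydrates the freed ortho phenol onto the aroyl carbonyl, giving 14 directly.

Step 12.
- What may go wrong: Friedel–Crafts-type C-propargylation at the very electron-rich ortho carbons of ring D may compete with O-attack on the copper allenylidene. Facial selectivity with this bulky phenol may also be poor.
- Fallback (sets out from 17, returns at 19): the configuration is fixed on the alcohol and transferred by an invertive substitution.
  - Racemic 17 is resolved with immobilised Candida antarctica lipase B and vinyl acetate in MTBE at 30 °C, stopped near half conversion.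
  - By the empirical size rule for lipase acylation of secondary alcohols, the R enantiomer should be acylated to 4-[(1R)-1-acetoxyprop-2-yn-1-yl]phenyl pivalate F4.
  - The unreacted 4-[(1S)-1-hydroxyprop-2-yn-1-yl]phenyl pivalate F5 is separated and set aside.
  - Neutral butanolysis of F4 with the same enzyme (n-BuOH, MTBE) leaves the aryl pivalate alone and should give 4-[(1R)-1-hydroxyprop-2-yn-1-yl]phenyl pivalate F6.
  - Mitsunobu etherification of 14 with F6 (PPh3, DIAD, toluene, −20 to 0 °C) proceeds with inversion to 19. The electron-poor ring E suppresses the ionisation that would cost enantiopurity.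

Step 13.
- What may go wrong: gold-assisted heterolysis of the propargylic C2–O1 bond may occur, or light- and heat-induced electrocyclic opening of the 2H-chromene. Either would erode the configuration at C2. The acid-sensitive flav-3-ene may also decompose.
- Fallback (sets out from 19, returns at 21): the same C4–C4a bond is closed from the same chain on O1, with the same symmetry argument, but at the aldehyde oxidation level, so that no chromene is ever formed.
  - Hydroboration of the terminal alkyne with dicyclohexylborane (THF, 0 °C) and oxidation with NaBO3·4H2O should give the aldehyde (3S)-3-aryloxy-3-[4-(pivaloyloxy)phenyl]propanal F7.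
  - BF3·OEt2 in CH2Cl2 at −78 °C brings about intramolecular Friedel–Crafts hydroxyalkylation at an ortho carbon of ring D. This gives the (2S)-flavan-4-ol F8 as a mixture of C4 epimers.
  - Et3SiH added to the same flask removes the doubly activated benzylic hydroxyl by ionic reduction, giving 21.

**Further compounds**

F1 | step 7 | 1-[2,4-bis(benzyloxy)-6-(methoxymethoxy)phenyl]ethanone | CC(=O)c1c(OCOC)cc(OCc2ccccc2)cc1OCc1ccccc1
F2 | step 7 | 1-[2,4-bis(benzyloxy)-6-(methoxymethoxy)phenyl]-2-[2,6-bis(benzyloxy)-4-(methoxymethoxy)phenyl]ethanone | O=C(Cc1c(OCc2ccccc2)cc(OCOC)cc1OCc1ccccc1)c1c(OCOC)cc(OCc2ccccc2)cc1OCc1ccccc1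
F3 | step 7 | 1-[2,4-bis(benzyloxy)-6-(methoxymethoxy)phenyl]-2-[2,6-bis(benzyloxy)-4-(methoxymethoxy)phenyl]-3-[4-(benzyloxy)phenyl]propane-1,3-dione | O=C(c1ccc(OCc2ccccc2)cc1)C(c1c(OCc2ccccc2)cc(OCOC)cc1OCc1ccccc1)C(=O)c1c(OCOC)cc(OCc2ccccc2)cc1OCc1ccccc1
F4 | step 12 | 4-[(1R)-1-acetoxyprop-2-yn-1-yl]phenyl pivalate | C#C[C@@H](OC(C)=O)c1ccc(OC(=O)C(C)(C)C)cc1
F5 | step 12 | 4-[(1S)-1-hydroxyprop-2-yn-1-yl]phenyl pivalate | C#C[C@H](O)c1ccc(OC(=O)C(C)(C)C)cc1
F6 | step 12 | 4-[(1R)-1-hydroxyprop-2-yn-1-yl]phenyl pivalate | C#C[C@@H](O)c1ccc(OC(=O)C(C)(C)C)cc1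
F7 | step 13 | (3S)-3-{3,5-bis(benzyloxy)-4-[5,7-bis(benzyloxy)-2-(4-benzyloxyphenyl)-4-oxo-4H-chromen-3-yl]phenoxy}-3-[4-(pivaloyloxy)phenyl]propanal | O=CC[C@@H](c1ccc(OC(=O)C(C)(C)C)cc1)Oc1cc(OCc2ccccc2)c(-c2c(-c3ccc(OCc4ccccc4)cc3)oc3cc(OCc4ccccc4)cc(OCc4ccccc4)c3c2=O)c(OCc2ccccc2)c1
F8 | step 13 | penta-O-benzyl 4'-O-pivaloyl (2S)-flavan-4-ol, both C4 epimers | O=c1c(-c2c(OCc3ccccc3)cc3c(c2OCc2ccccc2)C(O)C[C@@H](c2ccc(OC(=O)C(C)(C)C)cc2)O3)c(-c2ccc(OCc3ccccc3)cc2)oc2cc(OCc3ccccc3)cc(OCc3ccccc3)c12
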